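**Retrosynthetic overview**
1. Target 34 ⇐ C6 esterification and desilylation of epoxy alcohol 24 with the TES-protected (2R,3S)-acid 31, itself from a cis-β-lactone made by catalytic ketene–aldehyde cyclocondensation.
2. 24 ⇐ hydroxyl-directed epoxidation of C4=C5 after C8 tigloylation of the (1(10)E,4E)-germacradiene-6,8-diol core 20 (C6 and C8 told apart as TBS and TES ethers).
3. The ten-membered carbocycle (the only carbocycle, formed first; the epoxide second) ⇐ ring contraction of an 11-membered cyclic alkenyl boronate complex: selenium-triggered 1,2-shift of C3 from B to C4, then syn-elimination to the 4E alkene.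
4. Acyclic iodide/alkenylboronate 16 ⇐ diyne 9 by Zr-catalysed methylalumination/oxirane opening (C1=C10, C2, C3), Cu-catalysed alkyne borylation (C4–B) and Appel iodination.
5. The C6–C7–C8 triad of 9 ⇐ organocatalytic anti cross-aldol (3-methylbutanal + but-2-ynal), then reagent-controlled propargylboration.

Assumption: but-2-ynal and all reagents and catalysts are purchased; ring compounds are named with germacrane numbering (ring C1–C10, C14 on C10, C15 on C4, isopropyl on C7) and the CIP descriptors refer to that numbering.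

Step 1
Reactants: 1 3-methylbutanal; 2 but-2-ynal
Product: 3 (2R,3S)-3-hydroxy-2-(propan-2-yl)hex-4-ynal
Conditions: (R)-α,α-bis[3,5-bis(trifluoromethyl)phenyl]prolinol (10 mol %), H2O (3 equiv), 1,4-dioxane, rt; used crude
Reagents that add atoms: none
Why: Diarylprolinol-catalysed direct cross-aldol (enamine catalysis with an H-bonded, proline-type transition state) in which the non-enolisable ynal is the only acceptor, so the (R)-catalyst gives the anti adduct and sets C7 and C6.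

Step 2
Reactants: 3 (2R,3S)-3-hydroxy-2-(propan-2-yl)hex-4-ynal
Product: 4 (2R,3S)-3-[(tert-butyldimethylsilyl)oxy]-2-(propan-2-yl)hex-4-ynal
Conditions: TBSOTf, 2,6-lutidine, CH2Cl2, −78 °C
Reagents that add atoms: tert-butyldimethylsilyl trifluoromethanesulfonate, CC(C)(C)[Si](C)(C)OS(=O)(=O)C(F)(F)F
Why: Silyl ether formation under non-epimerising conditions stabilises the aldol and marks the C6 oxygen as the one to be freed late.

Step 3
Reactants: 4 (2R,3S)-3-[(tert-butyldimethylsilyl)oxy]-2-(propan-2-yl)hex-4-ynal; 5 3-bromoprop-1-yne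
Product: 8 (4R,5S,6S)-6-[(tert-butyldimethylsilyl)oxy]-5-(propan-2-yl)nona-1,7-diyn-4-ol, via allenylmagnesium bromide 6 (not isolated), via B-allenyldiisopinocampheylborane 7 (not isolated)
Conditions: 5, Mg, HgCl2 (cat.), Et2O, 0 °C; (+)-Ipc2BOMe, −78 °C → rt; 4, Et2O, −100 → −78 °C; NaOH, H2O2
Reagents that add atoms: none
Why: Brown asymmetric allenylboration (propargylation) through a closed six-membered SE2′ transition state, in which the l-Ipc2B reagent sets the C8 carbinol (R), the same isomer that Felkin–Anh/1,3-anti substrate bias is expected to favour (matched case).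

Step 4
Reactants: 8 (4R,5S,6S)-6-[(tert-butyldimethylsilyl)oxy]-5-(propan-2-yl)nona-1,7-diyn-4-ol
Product: 9 (4R,5S,6S)-6-[(tert-butyldimethylsilyl)oxy]-5-(propan-2-yl)-4-[(triethylsilyl)oxy]nona-1,7-diyne
Conditions: TESOTf, 2,6-lutidine, CH2Cl2, −78 → 0 °C
Reagents that add atoms: triethylsilyl trifluoromethanesulfonate, CC[Si](CC)(CC)OS(=O)(=O)C(F)(F)F
Why: Silylation gives a C8 ether that survives the organometallic steps but is more labile than the C6 TBS ether, so the two oxygens stay distinguishable.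

Step 5
Reactants: 9 (4R,5S,6S)-6-[(tert-butyldimethylsilyl)oxy]-5-(propan-2-yl)-4-[(triethylsilyl)oxy]nona-1,7-diyne; 10 trimethylaluminium; 11 oxirane
Product: 14 (3E,6R,7S,8S)-8-[(tert-butyldimethylsilyl)oxy]-4-methyl-7-(propan-2-yl)-6-[(triethylsilyl)oxy]undec-3-en-9-yn-1-ol, via alkenyldimethylalane 12 (not isolated), via lithium alkenylalanate 13 (not isolated)
Conditions: 10 (2 equiv), Cp2ZrCl2 (25 mol %), CH2Cl2, 0 °C → rt; excess 10 evaporated; n-BuLi (1 equiv), hexane/THF, −78 °C; 11, −78 → 0 °C; aq. NH4Cl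
Reagents that add atoms: none
Why: Negishi Zr-catalysed syn-methylalumination reacts only at the terminal alkyne and fixes the 1(10)E geometry, and the derived alanate opens oxirane with retention to add C2 and C3.

Step 6
Reactants: 14 (3E,6R,7S,8S)-8-[(tert-butyldimethylsilyl)oxy]-4-methyl-7-(propan-2-yl)-6-[(triethylsilyl)oxy]undec-3-en-9-yn-1-ol
Product: 15 (3E,6R,7S,8R,9Z)-8-[(tert-butyldimethylsilyl)oxy]-4-methyl-7-(propan-2-yl)-10-(4,4,5,5-tetramethyl-1,3,2-dioxaborolan-2-yl)-6-[(triethylsilyl)oxy]undeca-3,9-dien-1-ol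
Conditions: CuCl (10 mol %), PCy3 (12 mol %), NaOt-Bu (15 mol %), B2pin2, MeOH (2 equiv), toluene, rt
Reagents that add atoms: bis(pinacolato)diboron, CC1(C)OB(OC1(C)C)B1OC(C)(C)C(C)(C)O1
Why: Cu-catalysed syn-borylcupration/protonation (formal alkyne hydroboration) puts boron on the less hindered methyl-bearing carbon distal to the propargylic silyl ether, giving the alkenylboronate with B trans to C6.

Step 7
Reactants: 15 (3E,6R,7S,8R,9Z)-8-[(tert-butyldimethylsilyl)oxy]-4-methyl-7-(propan-2-yl)-10-(4,4,5,5-tetramethyl-1,3,2-dioxaborolan-2-yl)-6-[(triethylsilyl)oxy]undeca-3,9-dien-1-ol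
Product: 16 (3E,6R,7S,8R,9Z)-8-[(tert-butyldimethylsilyl)oxy]-1-iodo-4-methyl-7-(propan-2-yl)-10-(4,4,5,5-tetramethyl-1,3,2-dioxaborolan-2-yl)-6-[(triethylsilyl)oxy]undeca-3,9-diene
Conditions: I2, PPh3, imidazole, CH2Cl2, 0 °C
Reagents that add atoms: iodine, II
Why: Appel iodination of the only free (primary) alcohol under buffered conditions leaves the alkenylboronate and silyl ethers untouched.

Step 8
Reactants: 16 (3E,6R,7S,8R,9Z)-8-[(tert-butyldimethylsilyl)oxy]-1-iodo-4-methyl-7-(propan-2-yl)-10-(4,4,5,5-tetramethyl-1,3,2-dioxaborolan-2-yl)-6-[(triethylsilyl)oxy]undeca-3,9-diene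
Product: 20 (1(10)E,4E,6R,7S,8R)-6-O-(tert-butyldimethylsilyl)germacra-1(10),4-diene-6,8-diol, via cyclic boronate complex 17 (not isolated), via selenoboronic ester 18 (not isolated), via TES-protected macrocycle 19 (not isolated)
Conditions: t-BuLi (2.1 equiv), Et2O/THF (1 mM), −78 °C; PhSeCl, THF, −78 °C; mCPBA (1.05 equiv), −78 → −20 °C; then PPTS, MeOH, rt
Reagents that add atoms: none
Why: Proposed new method: iodine–lithium exchange at the primary iodide (faster than t-BuLi addition to the hindered boronate) lets C3–Li close on boron at high dilution to an 11-membered cyclic alkenyl boronate complex, PhSe+ attack at C5 then drives the 1,2-shift of C3 from B to C4 (anti to Se) and contracts the ring to the ten-membered carbocycle, and selenoxide syn-elimination of Se/B gives the 4E alkene stereospecifically (B trans to C6 becomes C3 trans to C6) before mild methanolysis removes only the TES group; the closest known chemistry is the intermolecular Zweifel-type selenium-mediated olefination of alkenyl boronate complexes and the electrophile-induced ring-contractive 1,2-metallate shift of five- and six-membered cyclic alkenyl boronate complexes, here extended to a macrocyclic ate complex as a carbocyclisation.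

Step 9
Reactants: 20 (1(10)E,4E,6R,7S,8R)-6-O-(tert-butyldimethylsilyl)germacra-1(10),4-diene-6,8-diol; 21 (E)-2-methylbut-2-enoyl chloride
Product: 22 (1(10)E,4E,6R,7S,8R)-6-O-(tert-butyldimethylsilyl)-8-O-tigloylgermacra-1(10),4-diene-6,8-diol
Conditions: Et3N, DMAP (cat.), CH2Cl2, 0 °C → rt
Reagents that add atoms: none
Why: DMAP-catalysed acylation of the only free hydroxyl (C8) installs the tiglate without touching the E geometry of the acyl group.

Step 10
Reactants: 22 (1(10)E,4E,6R,7S,8R)-6-O-(tert-butyldimethylsilyl)-8-O-tigloylgermacra-1(10),4-diene-6,8-diol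
Product: 23 (1(10)E,4E,6R,7R,8R)-8-O-tigloylgermacra-1(10),4-diene-6,8-diol
Conditions: HF·pyridine, pyridine/THF, 0 °C → rt
Reagents that add atoms: none
Why: Buffered fluoride desilylation frees the allylic C6 hydroxyl under non-basic conditions that avoid 1,3-acyl migration of the tiglate (the C7 descriptor changes only through CIP priorities).

Step 11
Reactants: 23 (1(10)E,4E,6R,7R,8R)-8-O-tigloylgermacra-1(10),4-diene-6,8-diol
Product: 24 (1(10)E,4R,5R,6S,7R,8R)-4,5-epoxy-8-O-tigloylgermacr-1(10)-ene-6,8-diol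
Conditions: VO(acac)2 (5 mol %), t-BuOOH (1.5 equiv), CH2Cl2, 0 °C
Reagents that add atoms: tert-butyl hydroperoxide, CC(C)(C)OO
Why: Hydroxyl-directed vanadium-catalysed epoxidation touches only the allylic C4=C5 bond, and A(1,3) strain between the C4 methyl and C6 holds C6–H in the alkene plane so oxygen is delivered syn to the hydroxyl, giving the threo (4R,5R) trans-epoxide.

Step 12
Reactants: 25 propanoyl chloride; 26 acetaldehyde
Product: 28 (3R,4S)-3,4-dimethyloxetan-2-one, via methylketene 27 (not isolated)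
Conditions: O-TMS-quinine (10 mol %), LiClO4, i-Pr2NEt, CH2Cl2/Et2O, −78 °C
Reagents that add atoms: none
Why: Cinchona alkaloid/Lewis acid-catalysed ketene–aldehyde cyclocondensation (stepwise aldol–lactonisation) gives the cis-β-lactone and sets both side-chain stereocentres; the alkaloid pseudoenantiomer is chosen to give (3R,4S).

Step 13
Reactants: 28 (3R,4S)-3,4-dimethyloxetan-2-one
Product: 29 (2R,3S)-3-hydroxy-2-methylbutanoic acid
Conditions: LiOH, THF/H2O, 0 °C; then 1 M HCl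
Reagents that add atoms: lithium hydroxide, [Li+].[OH-]
Why: Saponification by acyl–oxygen cleavage of the strained lactone at 0 °C leaves both stereocentres untouched.

Step 14
Reactants: 29 (2R,3S)-3-hydroxy-2-methylbutanoic acid
Product: 31 (2R,3S)-2-methyl-3-[(triethylsilyl)oxy]butanoic acid, via bis-silylated acid 30 (not isolated)
Conditions: TESCl (2.2 equiv), imidazole, DMF, 0 °C → rt; then THF/MeOH/H2O, rt
Reagents that add atoms: chlorotriethylsilane, CC[Si](Cl)(CC)CC
Why: Bis-silylation followed by selective hydrolysis of the much more labile silyl ester gives the O-protected acid.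

Step 15
Reactants: 24 (1(10)E,4R,5R,6S,7R,8R)-4,5-epoxy-8-O-tigloylgermacr-1(10)-ene-6,8-diol; 31 (2R,3S)-2-methyl-3-[(triethylsilyl)oxy]butanoic acid
Product: 33 (1(10)E,4R,5R,6S,7S,8R)-4,5-epoxy-6-O-[(2R,3S)-2-methyl-3-(triethylsilyloxy)butanoyl]-8-O-tigloylgermacr-1(10)-ene-6,8-diol, via Yamaguchi mixed anhydride 32 (not isolated)
Conditions: 31, 2,4,6-trichlorobenzoyl chloride, Et3N, toluene, rt; then 24, DMAP, toluene, rt
Reagents that add atoms: none
Why: Yamaguchi esterification acylates the hindered C6 hydroxyl under non-acidic conditions that spare the epoxide and avoid Payne rearrangement.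

Step 16
Reactants: 33 (1(10)E,4R,5R,6S,7S,8R)-4,5-epoxy-6-O-[(2R,3S)-2-methyl-3-(triethylsilyloxy)butanoyl]-8-O-tigloylgermacr-1(10)-ene-6,8-diol
Product: 34 CNP0159364.1
Conditions: HF·pyridine, pyridine/THF, 0 °C
Reagents that add atoms: none
Why: Buffered fluoride cleavage of the single TES ether releases the side-chain hydroxyl without opening the epoxide or migrating the esters.

**Compound list**
1 | 3-methylbutanal | CC(C)CC=O | starting material
2 | but-2-ynal | CC#CC=O | starting material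
3 | (2R,3S)-3-hydroxy-2-(propan-2-yl)hex-4-ynal | CC#C[C@@H](O)[C@H](C=O)C(C)C | intermediate
4 | (2R,3S)-3-[(tert-butyldimethylsilyl)oxy]-2-(propan-2-yl)hex-4-ynal | CC#C[C@@H](O[Si](C)(C)C(C)(C)C)[C@H](C=O)C(C)C | intermediate
5 | 3-bromoprop-1-yne (propargyl bromide) | C#CCBr | starting material
6 | allenylmagnesium bromide | C=C=C[Mg]Br | intermediate
7 | B-allenyldiisopinocampheylborane (l-Ipc series, from (+)-Ipc2BOMe) | C=C=CB([C@H]1C[C@H]2C[C@@H]([C@@H]1C)C2(C)C)[C@H]1C[C@H]2C[C@@H]([C@@H]1C)C2(C)C | intermediate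
8 | (4R,5S,6S)-6-[(tert-butyldimethylsilyl)oxy]-5-(propan-2-yl)nona-1,7-diyn-4-ol | CC#C[C@@H](O[Si](C)(C)C(C)(C)C)[C@H]([C@H](O)CC#C)C(C)C | intermediate
9 | (4R,5S,6S)-6-[(tert-butyldimethylsilyl)oxy]-5-(propan-2-yl)-4-[(triethylsilyl)oxy]nona-1,7-diyne | CC#C[C@@H](O[Si](C)(C)C(C)(C)C)[C@H]([C@H](O[Si](CC)(CC)CC)CC#C)C(C)C | intermediate
10 | trimethylaluminium | C[Al](C)C | starting material
11 | oxirane | C1CO1 | starting material
12 | [(1E,4R,5S,6S)-6-(tert-butyldimethylsilyloxy)-2-methyl-5-(propan-2-yl)-4-(triethylsilyloxy)non-1-en-7-yn-1-yl]dimethylalane | C[Al](C)/C=C(\C)C[C@@H](O[Si](CC)(CC)CC)[C@@H]([C@H](O[Si](C)(C)C(C)(C)C)C#CC)C(C)C | intermediate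
13 | lithium butyl(dimethyl)[(1E,4R,5S,6S)-alkenyl]alanate derived from 12 | [Li+].CCCC[Al-](C)(C)/C=C(\C)C[C@@H](O[Si](CC)(CC)CC)[C@@H]([C@H](O[Si](C)(C)C(C)(C)C)C#CC)C(C)C | intermediate
14 | (3E,6R,7S,8S)-8-[(tert-butyldimethylsilyl)oxy]-4-methyl-7-(propan-2-yl)-6-[(triethylsilyl)oxy]undec-3-en-9-yn-1-ol | OCC/C=C(\C)C[C@@H](O[Si](CC)(CC)CC)[C@@H]([C@H](O[Si](C)(C)C(C)(C)C)C#CC)C(C)C | intermediate
15 | (3E,6R,7S,8R,9Z)-8-[(tert-butyldimethylsilyl)oxy]-4-methyl-7-(propan-2-yl)-10-(4,4,5,5-tetramethyl-1,3,2-dioxaborolan-2-yl)-6-[(triethylsilyl)oxy]undeca-3,9-dien-1-ol | OCC/C=C(\C)C[C@@H](O[Si](CC)(CC)CC)[C@@H]([C@H](O[Si](C)(C)C(C)(C)C)/C=C(\C)B1OC(C)(C)C(C)(C)O1)C(C)C | intermediate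
16 | (3E,6R,7S,8R,9Z)-8-[(tert-butyldimethylsilyl)oxy]-1-iodo-4-methyl-7-(propan-2-yl)-10-(4,4,5,5-tetramethyl-1,3,2-dioxaborolan-2-yl)-6-[(triethylsilyl)oxy]undeca-3,9-diene | ICC/C=C(\C)C[C@@H](O[Si](CC)(CC)CC)[C@@H]([C@H](O[Si](C)(C)C(C)(C)C)/C=C(\C)B1OC(C)(C)C(C)(C)O1)C(C)C | intermediate
17 | lithium 11-membered cyclic (pinacolato)boronate complex: B bonded to C3 and C4; 1(10)E; B trans to C6 across C4=C5; (6R,7S,8R) | [Li+].CC1(C)O[B-]2(OC1(C)C)CC/C=C(\C)C[C@@H](O[Si](CC)(CC)CC)[C@H](C(C)C)[C@H](O[Si](C)(C)C(C)(C)C)/C=C2\C | intermediate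
18 | (1(10)E,4S,5S,6S,7S,8R)-4-(pinacolboryl)-5-(phenylselanyl)-6-O-TBS-8-O-TES-germacr-1(10)-ene-6,8-diol (anti adduct; the diastereomer from the other alkene face converges to the same alkene) | C[C@@]1(B2OC(C)(C)C(C)(C)O2)CC/C=C(\C)C[C@@H](O[Si](CC)(CC)CC)[C@H](C(C)C)[C@H](O[Si](C)(C)C(C)(C)C)[C@H]1[Se]c1ccccc1 | intermediate
19 | (1(10)E,4E,6R,7S,8R)-6-O-(tert-butyldimethylsilyl)-8-O-(triethylsilyl)germacra-1(10),4-diene-6,8-diol | C/C1=C\[C@@H](O[Si](C)(C)C(C)(C)C)[C@@H](C(C)C)[C@H](O[Si](CC)(CC)CC)C/C(C)=C/CC1 | intermediate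
20 | (1(10)E,4E,6R,7S,8R)-6-O-(tert-butyldimethylsilyl)germacra-1(10),4-diene-6,8-diol | C/C1=C\[C@@H](O[Si](C)(C)C(C)(C)C)[C@@H](C(C)C)[C@H](O)C/C(C)=C/CC1 | intermediate
21 | (E)-2-methylbut-2-enoyl chloride (tigloyl chloride) | C/C=C(\C)C(Cl)=O | starting material
22 | (1(10)E,4E,6R,7S,8R)-6-O-(tert-butyldimethylsilyl)-8-O-tigloylgermacra-1(10),4-diene-6,8-diol | C/C1=C\[C@@H](O[Si](C)(C)C(C)(C)C)[C@@H](C(C)C)[C@H](OC(=O)/C(C)=C/C)C/C(C)=C/CC1 | intermediate
23 | (1(10)E,4E,6R,7R,8R)-8-O-tigloylgermacra-1(10),4-diene-6,8-diol | C/C1=C\[C@@H](O)[C@@H](C(C)C)[C@H](OC(=O)/C(C)=C/C)C/C(C)=C/CC1 | intermediate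
24 | (1(10)E,4R,5R,6S,7R,8R)-4,5-epoxy-8-O-tigloylgermacr-1(10)-ene-6,8-diol | C/C=C(\C)C(=O)O[C@@H]1C/C(C)=C/CC[C@@]2(C)O[C@@H]2[C@@H](O)[C@H]1C(C)C | intermediate
25 | propanoyl chloride | CCC(Cl)=O | starting material
26 | acetaldehyde | CC=O | starting material
27 | methylketene (prop-1-en-1-one) | CC=C=O | intermediate
28 | (3R,4S)-3,4-dimethyloxetan-2-one | C[C@@H]1[C@H](C)OC1=O | intermediate
29 | (2R,3S)-3-hydroxy-2-methylbutanoic acid | C[C@H](O)[C@@H](C)C(=O)O | intermediate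
30 | triethylsilyl (2R,3S)-2-methyl-3-[(triethylsilyl)oxy]butanoate | C[C@H](O[Si](CC)(CC)CC)[C@@H](C)C(=O)O[Si](CC)(CC)CC | intermediate
31 | (2R,3S)-2-methyl-3-[(triethylsilyl)oxy]butanoic acid | C[C@H](O[Si](CC)(CC)CC)[C@@H](C)C(=O)O | intermediate
32 | (2R,3S)-2-methyl-3-[(triethylsilyl)oxy]butanoic 2,4,6-trichlorobenzoic anhydride | C[C@H](O[Si](CC)(CC)CC)[C@@H](C)C(=O)OC(=O)c1c(Cl)cc(Cl)cc1Cl | intermediate
33 | (1(10)E,4R,5R,6S,7S,8R)-4,5-epoxy-6-O-[(2R,3S)-2-methyl-3-(triethylsilyloxy)butanoyl]-8-O-tigloylgermacr-1(10)-ene-6,8-diol | C/C=C(\C)C(=O)O[C@@H]1C/C(C)=C/CC[C@@]2(C)O[C@@H]2[C@@H](OC(=O)[C@H](C)[C@H](C)O[Si](CC)(CC)CC)[C@H]1C(C)C | intermediate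
34 | CNP0159364.1: (1(10)E,4R,5R,6S,7S,8R)-4,5-epoxy-6-O-[(2R,3S)-3-hydroxy-2-methylbutanoyl]-8-O-tigloylgermacr-1(10)-ene-6,8-diol | C/C=C(\C)C(=O)O[C@@H]1C/C(C)=C/CC[C@@]2(C)O[C@@H]2[C@@H](OC(=O)[C@H](C)[C@H](C)O)[C@H]1C(C)C | target

**Totals and risks**

Total step count: 16. Longest linear sequence: 13 steps (steps 1–11, 15, 16); steps 12–14 make the side-chain acid.

The three steps most likely to fail are 8, 3 and 6.

Step 8 is the new ring contraction. The risk is that the alkyllithium forms oligomeric boronate complexes instead of the 11-membered one, or that t-BuLi adds to boron. The fallback uses known chemistry and sets out from 16. Iododeboronation with retention (NaOH, I2, THF, 0 °C) gives (3E,6R,7S,8S,9E)-8-[(tert-butyldimethylsilyl)oxy]-1,10-diiodo-4-methyl-7-(propan-2-yl)-6-[(triethylsilyl)oxy]undeca-3,9-diene F1. Chemoselective zinc insertion into the primary C–I bond (Zn dust, LiCl, THF, rt) gives the alkylzinc iodide F2. An intramolecular Negishi coupling (Pd(PPh3)4, THF, 1 mM, 50 °C, retention at C4) closes the ten-membered ring to 19, which is methanolysed (PPTS, MeOH) exactly as in step 8, so the route is rejoined at 20.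

Step 3 is the propargylboration of a hindered α-branched aldehyde. The risk is poor diastereoselectivity if the reagent and substrate preferences turn out mismatched. The fallback sets out from 4. An unselective Barbier propargylation (Zn, 5, THF/aq. NH4Cl) proceeds through allenylzinc bromide F3 to the C4-epimeric mixture (4RS,5S,6S)-6-[(tert-butyldimethylsilyl)oxy]-5-(propan-2-yl)nona-1,7-diyn-4-ol F4. Dess–Martin oxidation gives (5R,6S)-6-[(tert-butyldimethylsilyl)oxy]-5-(propan-2-yl)nona-1,7-diyn-4-one F5. A reagent-controlled CBS reduction ((S)-Me-CBS, catecholborane, toluene, −78 °C, with the branched C5 side as the large group) then returns to 8.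

Step 6 is the alkyne borylation. The risk is boron ending up on the wrong alkyne carbon next to the bulky silyl ether. The fallback sets out from 14. Hydrozirconation (Cp2Zr(H)Cl, THF, syn, Zr on the methyl-bearing carbon) and iodinolysis give (3E,6R,7S,8S,9E)-8-[(tert-butyldimethylsilyl)oxy]-10-iodo-4-methyl-7-(propan-2-yl)-6-[(triethylsilyl)oxy]undeca-3,9-dien-1-ol F6. A Miyaura borylation with retention (PdCl2(PPh3)2, PPh3, KOPh, B2pin2, toluene, 50 °C) returns to 15.

Further compounds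
F1 | step 8 | (3E,6R,7S,8S,9E)-8-[(tert-butyldimethylsilyl)oxy]-1,10-diiodo-4-methyl-7-(propan-2-yl)-6-[(triethylsilyl)oxy]undeca-3,9-diene | ICC/C=C(\C)C[C@@H](O[Si](CC)(CC)CC)[C@@H]([C@H](O[Si](C)(C)C(C)(C)C)/C=C(\C)I)C(C)C
F2 | step 8 | alkylzinc iodide from F1 (zinc on C1 of the undecadiene chain) | I[Zn]CC/C=C(\C)C[C@@H](O[Si](CC)(CC)CC)[C@@H]([C@H](O[Si](C)(C)C(C)(C)C)/C=C(\C)I)C(C)C
F3 | step 3 | allenylzinc bromide | C=C=C[Zn]Br
F4 | step 3 | (4RS,5S,6S)-6-[(tert-butyldimethylsilyl)oxy]-5-(propan-2-yl)nona-1,7-diyn-4-ol | CC#C[C@@H](O[Si](C)(C)C(C)(C)C)[C@H](C(O)CC#C)C(C)C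
F5 | step 3 | (5R,6S)-6-[(tert-butyldimethylsilyl)oxy]-5-(propan-2-yl)nona-1,7-diyn-4-one | CC#C[C@@H](O[Si](C)(C)C(C)(C)C)[C@H](C(=O)CC#C)C(C)C
F6 | step 6 | (3E,6R,7S,8S,9E)-8-[(tert-butyldimethylsilyl)oxy]-10-iodo-4-methyl-7-(propan-2-yl)-6-[(triethylsilyl)oxy]undeca-3,9-dien-1-ol | OCC/C=C(\C)C[C@@H](O[Si](CC)(CC)CC)[C@@H]([C@H](O[Si](C)(C)C(C)(C)C)/C=C(\C)I)C(C)C
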